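The ten-membered carbocycle (C1–C10) is disconnected at its allylic C9–C10 bond, the 1,10-epoxide being read back to the C1=C10 (E) olefin so that C10 becomes an alkenyl carbon. The key step, a nickel-catalysed intramolecular reductive alkenyl–alkyl coupling, joins the C10 iodide to the C9 terminus of an acyclic precursor that already carries the cis-fused α-methylene-γ-lactone (O, C6, C7, C11, C12), the C4=C5 (Z) olefin, the C3 silyl ether and the C8 furoate; these turn elements fold the chain. One operation closes the ring and transfers the olefin geometry; epoxidation of the exposed face and desilylation finish the route. The precursor comes from an indium Barbier union of two fragments.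

Key step: step 14

Remark: germacranolide numbering is used throughout (C1/C10 epoxide, C3 carbinol, C4=C5, lactone oxygen on C6, ring fusion C7, ester on C8, C11=C13 methylidene, C12 carbonyl); (S)-glyceraldehyde acetonide is taken as a purchasable building block.

Step 1
Reactants: 1 pent-3-yn-1-ol
Product: 2 (3E)-4-iodopent-3-en-1-ol
Conditions: Cp2Zr(H)Cl (2.5 equiv), THF, rt then 45 °C; then I2, 0 °C
Reagents that add atoms: iodine, [I][I]
Why: Hydrozirconation–iodination: syn addition of Zr–H with zirconium settling on the less hindered alkyne carbon next to the methyl group under equilibrating conditions, then iodinolysis with retention, should give the (E)-2-iodoalkene that later becomes C1=C10.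

Step 2
Reactants: 2 (3E)-4-iodopent-3-en-1-ol
Product: 3 (3E)-4-iodopent-3-enal
Conditions: Dess–Martin periodinane, NaHCO3, CH2Cl2, 0 °C; used crude
Reagents that add atoms: none
Why: Buffered Dess–Martin oxidation should give the β,γ-unsaturated aldehyde without migration of the olefin into conjugation.

Step 3
Reactants: 3 (3E)-4-iodopent-3-enal; 4 methyl propiolate
Product: 5 methyl (4S,6E)-4-hydroxy-7-iodooct-6-en-2-ynoate
Conditions: Me2Zn, ProPhenol ligand (the enantiomer that delivers the 4S alcohol, 20 mol%), Ph3P=O (40 mol%), toluene, 4 °C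
Reagents that add atoms: none
Why: Catalytic asymmetric alkynylation of the aldehyde by the dinuclear zinc–ProPhenol alkynylide should set the carbinol (C3 of the target) by ligand-controlled face selection.

Step 4
Reactants: 5 methyl (4S,6E)-4-hydroxy-7-iodooct-6-en-2-ynoate
Product: 6 methyl (4S,6E)-4-(tert-butyldimethylsilyloxy)-7-iodooct-6-en-2-ynoate
Conditions: TBSCl, imidazole, DMF, rt
Reagents that add atoms: tert-butyldimethylsilyl chloride, CC(C)(C)[Si](C)(C)Cl
Why: Silyl ether formation protects the propargylic alcohol so that the cuprate adduct cannot lactonise and C3–O stays masked to the end.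

Step 5
Reactants: 6 methyl (4S,6E)-4-(tert-butyldimethylsilyloxy)-7-iodooct-6-en-2-ynoate
Product: 7 methyl (2Z,4S,6E)-4-(tert-butyldimethylsilyloxy)-7-iodo-3-methylocta-2,6-dienoate
Conditions: Me2CuLi (1.5 equiv), THF, −78 °C; sat. aq. NH4Cl at −78 °C
Reagents that add atoms: lithium dimethylcuprate, [Li+].C[Cu-]C
Why: Syn carbocupration of the ynoate followed by low-temperature protonation with retention places CH3 and H cis, which should give the (Z)-enoate that maps onto the C4=C5 olefin, the alkenyl iodide being inert at −78 °C.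

Step 6
Reactants: 7 methyl (2Z,4S,6E)-4-(tert-butyldimethylsilyloxy)-7-iodo-3-methylocta-2,6-dienoate
Product: 8 (2Z,4S,6E)-4-(tert-butyldimethylsilyloxy)-7-iodo-3-methylocta-2,6-dien-1-ol
Conditions: DIBAL-H (2.2 equiv), CH2Cl2, −78 °C
Reagents that add atoms: none
Why: DIBAL-H 1,2-reduction of the enoate should give the (Z)-allylic alcohol without touching the alkenyl iodide or the silyl ether.

Step 7
Reactants: 8 (2Z,4S,6E)-4-(tert-butyldimethylsilyloxy)-7-iodo-3-methylocta-2,6-dien-1-ol
Product: 9 (2Z,4S,6E)-4-(tert-butyldimethylsilyloxy)-7-iodo-3-methylocta-2,6-dienal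
Conditions: MnO2, CH2Cl2, rt, dark
Reagents that add atoms: none
Why: Neutral allylic oxidation with MnO2 should give the (Z)-enal without Z/E isomerisation.

Step 8
Reactants: 10 (S)-glyceraldehyde acetonide; 11 methyl acrylate
Product: 12 methyl 2-{hydroxy[(4S)-2,2-dimethyl-1,3-dioxolan-4-yl]methyl}prop-2-enoate (both carbinol epimers)
Conditions: DABCO (0.5 equiv), dioxane/H2O (1:1), rt
Reagents that add atoms: none
Why: Morita–Baylis–Hillman reaction; the new carbinol centre is erased in the next step, so its configuration is irrelevant.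

Step 9
Reactants: 12 methyl 2-{hydroxy[(4S)-2,2-dimethyl-1,3-dioxolan-4-yl]methyl}prop-2-enoate
Product: 13 methyl (2Z)-2-(bromomethyl)-3-[(4R)-2,2-dimethyl-1,3-dioxolan-4-yl]prop-2-enoate
Conditions: NBS, Me2S, CH2Cl2, 0 °C to rt
Reagents that add atoms: N-bromosuccinimide, O=C1CCC(=O)N1Br
Why: Bromosulfonium-mediated SN2′ bromination of the Baylis–Hillman alcohol should give the thermodynamically preferred (Z)-2-(bromomethyl)enoate from both epimers, the acetonide surviving the non-acidic conditions.

Step 10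
Reactants: 9 (2Z,4S,6E)-4-(tert-butyldimethylsilyloxy)-7-iodo-3-methylocta-2,6-dienal; 13 methyl (2Z)-2-(bromomethyl)-3-[(4R)-2,2-dimethyl-1,3-dioxolan-4-yl]prop-2-enoate
Product: 15 cis-lactone acetonide (6S,7S; C8 epimeric to the target), via hydroxy ester 14 (not isolated)
Conditions: indium powder, THF/H2O (1:1), rt; then PPTS (cat.), CH2Cl2, rt
Reagents that add atoms: none
Why: Indium Barbier allylation through a chair transition state with the γ-substituent of the (Z)-2-(alkoxycarbonyl)allyl reagent axial should give the syn adduct (cis-lactone after acid-catalysed lactonisation), and C6–C7 bond formation anti to the allylic C8–O bond with H8 eclipsing the olefin (Felkin–Anh-type control, the chelated model leading to the same face) should set C6 and C7 in the target sense relative to the C8 centre taken from 10.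

Step 11
Reactants: 15 cis-lactone acetonide
Product: 16 cis-lactone 8,9-diol
Conditions: CuCl2·2H2O, MeCN, 0 °C to rt
Reagents that add atoms: none
Why: Mild Lewis-acid-promoted hydrolysis of the terminal acetonide should spare the allylic TBS ether and the allylic lactone.

Step 12
Reactants: 16 cis-lactone 8,9-diol
Product: 17 C9 mono-tosylate (C8–OH free)
Conditions: TsCl, Bu2SnO (5 mol%), Et3N, CH2Cl2, 0 °C
Reagents that add atoms: p-toluenesulfonyl chloride, Cc1ccc(cc1)S(=O)(=O)Cl
Why: Stannylene-acetal-catalysed sulfonylation should select the primary hydroxyl of the 1,2-diol.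

Step 13
Reactants: 17 C9 mono-tosylate; 18 furan-3-carboxylic acid
Product: 19 C8 furoate C9 tosylate (8S)
Conditions: PPh3, DIAD, toluene, 0 °C to rt
Reagents that add atoms: none
Why: Mitsunobu esterification: SN2 displacement of the C8 oxyphosphonium by furan-3-carboxylate should install the ester and invert C8 to the target configuration, the primary tosylate being a non-participating spectator.

Step 14
Reactants: 19 C8 furoate C9 tosylate
Product: 21 (3S,6S,7R,8R)-3-(tert-butyldimethylsilyloxy)-8-(furan-3-carbonyloxy)germacra-1(10)E,4Z,11(13)-trien-12,6-olide, via primary iodide 20 (not isolated)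
Conditions: NiI2 (30 mol%), 4,4′-di-tert-butyl-2,2′-bipyridine (30 mol%), NaI (2 equiv), Mn powder (4 equiv), pyridine (10 mol%), DMA, 40 °C, syringe-pump addition to 2 mM
Reagents that add atoms: none
Why: Proposed new method: zerovalent nickel (NiI2 reduced by Mn) should add oxidatively to the C10–I bond while iodide exchange turns the C9 tosylate into iodide 20, which low-valent nickel reduces to the primary C9 radical; capture of this radical by the alkenylnickel and reductive elimination from trivalent nickel forge C9–C10, which is the mechanism of the known nickel-catalysed reductive cross-electrophile coupling of alkenyl halides with primary alkyl halides or tosylates, the closest reaction type, not yet used to close a ten-membered carbocycle. The ring C1–C10 closes in a 10-endo sense with respect to the alkenyl unit (C1 and C10 both end up in the ring), the E geometry of C1=C10 is carried over from the alkenyl iodide with retention, and no stereocentre is formed. The step needs cyclisation to win over oligomerisation, over radical addition to the α-methylene lactone and over loss or 1,2-shift of the β-acyloxy group; slow addition to high dilution, the fold imposed by the cis-lactone (C6/C7) and the Z C4=C5 olefin, Mn as a reductant that does not insert into the C–I bond, and the slow 1,2-acyloxy shift of β-acyloxyalkyl radicals should secure this. Attack of the C9 radical on C13 or C11 would be 5-endo or 4-exo and is geometrically disfavoured, and the hindered allylic C6–O bond should be spared because oxidative addition to the alkenyl iodide is much faster.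

Step 15
Reactants: 21 macrocyclic triene
Product: 22 (1R,3S,6S,7R,8R,10R)-1,10-epoxy-3-(tert-butyldimethylsilyloxy)-8-(furan-3-carbonyloxy)germacra-4Z,11(13)-dien-12,6-olide
Conditions: mCPBA (1.05 equiv), NaHCO3, CH2Cl2, 0 °C
Reagents that add atoms: m-chloroperoxybenzoic acid, OOC(=O)c1cccc(Cl)c1
Why: Prilezhaev epoxidation should pick the electron-rich C1=C10 olefin (C4=C5 is deactivated by two allylic C–O bonds and shielded by the silyl ether, C11=C13 is electron-poor) and attack its outer face anti to the C8 furoate in the conformer with C14 and the C8 ester on the same side, setting C1 and C10 (both R) by macrocyclic control.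

Step 16
Reactants: 22 silylated epoxide
Product: 23 (1R,3S,6S,7R,8R,10R)-1,10-epoxy-8-(furan-3-carbonyloxy)-3-hydroxygermacra-4Z,11(13)-dien-12,6-olide (CNP0390850.1)
Conditions: HF·pyridine, pyridine, THF, 0 °C to rt
Reagents that add atoms: none
Why: Buffered fluoride-mediated desilylation should free the C3 hydroxyl without opening the epoxide or adding to the α-methylene lactone.

Compound list

1 | pent-3-yn-1-ol | CC#CCCO | starting material
2 | (3E)-4-iodopent-3-en-1-ol | OCC/C=C(\C)I | intermediate
3 | (3E)-4-iodopent-3-enal | O=CC/C=C(\C)I | intermediate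
4 | methyl propiolate | C#CC(=O)OC | starting material
5 | methyl (4S,6E)-4-hydroxy-7-iodooct-6-en-2-ynoate | COC(=O)C#C[C@@H](O)C/C=C(\C)I | intermediate
6 | methyl (4S,6E)-4-(tert-butyldimethylsilyloxy)-7-iodooct-6-en-2-ynoate | COC(=O)C#C[C@@H](O[Si](C)(C)C(C)(C)C)C/C=C(\C)I | intermediate
7 | methyl (2Z,4S,6E)-4-(tert-butyldimethylsilyloxy)-7-iodo-3-methylocta-2,6-dienoate | COC(=O)/C=C(/C)[C@@H](O[Si](C)(C)C(C)(C)C)C/C=C(\C)I | intermediate
8 | (2Z,4S,6E)-4-(tert-butyldimethylsilyloxy)-7-iodo-3-methylocta-2,6-dien-1-ol | OC/C=C(/C)[C@@H](O[Si](C)(C)C(C)(C)C)C/C=C(\C)I | intermediate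
9 | (2Z,4S,6E)-4-(tert-butyldimethylsilyloxy)-7-iodo-3-methylocta-2,6-dienal | O=C/C=C(/C)[C@@H](O[Si](C)(C)C(C)(C)C)C/C=C(\C)I | intermediate
10 | (4S)-2,2-dimethyl-1,3-dioxolane-4-carbaldehyde ((S)-glyceraldehyde acetonide) | O=C[C@@H]1COC(C)(C)O1 | starting material
11 | methyl acrylate | C=CC(=O)OC | starting material
12 | methyl 2-{hydroxy[(4S)-2,2-dimethyl-1,3-dioxolan-4-yl]methyl}prop-2-enoate (both carbinol epimers) | C=C(C(=O)OC)C(O)[C@@H]1COC(C)(C)O1 | intermediate
13 | methyl (2Z)-2-(bromomethyl)-3-[(4R)-2,2-dimethyl-1,3-dioxolan-4-yl]prop-2-enoate | COC(=O)/C(CBr)=C/[C@@H]1COC(C)(C)O1 | intermediate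
14 | methyl (3S,4S,5Z,7S,9E)-7-(tert-butyldimethylsilyloxy)-3-[(4R)-2,2-dimethyl-1,3-dioxolan-4-yl]-4-hydroxy-10-iodo-6-methyl-2-methylideneundeca-5,9-dienoate | C=C(C(=O)OC)[C@@H]([C@@H](O)/C=C(/C)[C@@H](O[Si](C)(C)C(C)(C)C)C/C=C(\C)I)[C@@H]1COC(C)(C)O1 | intermediate (not isolated)
15 | (4S,5S)-5-[(1Z,3S,5E)-3-(tert-butyldimethylsilyloxy)-6-iodo-2-methylhepta-1,5-dien-1-yl]-4-[(4R)-2,2-dimethyl-1,3-dioxolan-4-yl]-3-methylideneoxolan-2-one | C=C1C(=O)O[C@@H](/C=C(/C)[C@@H](O[Si](C)(C)C(C)(C)C)C/C=C(\C)I)[C@H]1[C@@H]2COC(C)(C)O2 | intermediate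
16 | (4R,5S)-5-[(1Z,3S,5E)-3-(tert-butyldimethylsilyloxy)-6-iodo-2-methylhepta-1,5-dien-1-yl]-4-[(1R)-1,2-dihydroxyethyl]-3-methylideneoxolan-2-one | C=C1C(=O)O[C@@H](/C=C(/C)[C@@H](O[Si](C)(C)C(C)(C)C)C/C=C(\C)I)[C@H]1[C@@H](O)CO | intermediate
17 | (2R)-2-[(2S,3R)-2-[(1Z,3S,5E)-3-(tert-butyldimethylsilyloxy)-6-iodo-2-methylhepta-1,5-dien-1-yl]-4-methylidene-5-oxooxolan-3-yl]-2-hydroxyethyl 4-methylbenzenesulfonate | C=C1C(=O)O[C@@H](/C=C(/C)[C@@H](O[Si](C)(C)C(C)(C)C)C/C=C(\C)I)[C@H]1[C@@H](O)COS(=O)(=O)c2ccc(C)cc2 | intermediate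
18 | furan-3-carboxylic acid | OC(=O)c1ccoc1 | starting material
19 | (1S)-1-[(2S,3S)-2-[(1Z,3S,5E)-3-(tert-butyldimethylsilyloxy)-6-iodo-2-methylhepta-1,5-dien-1-yl]-4-methylidene-5-oxooxolan-3-yl]-2-(4-methylbenzenesulfonyloxy)ethyl furan-3-carboxylate | C=C1C(=O)O[C@@H](/C=C(/C)[C@@H](O[Si](C)(C)C(C)(C)C)C/C=C(\C)I)[C@H]1[C@H](OC(=O)c2ccoc2)COS(=O)(=O)c3ccc(C)cc3 | intermediate
20 | (1S)-1-[(2S,3S)-2-[(1Z,3S,5E)-3-(tert-butyldimethylsilyloxy)-6-iodo-2-methylhepta-1,5-dien-1-yl]-4-methylidene-5-oxooxolan-3-yl]-2-iodoethyl furan-3-carboxylate | C=C1C(=O)O[C@@H](/C=C(/C)[C@@H](O[Si](C)(C)C(C)(C)C)C/C=C(\C)I)[C@H]1[C@H](OC(=O)c2ccoc2)CI | intermediate (not isolated)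
21 | (3S,6S,7R,8R)-3-(tert-butyldimethylsilyloxy)-8-(furan-3-carbonyloxy)germacra-1(10)E,4Z,11(13)-trien-12,6-olide | C=C1C(=O)O[C@H]2/C=C(/C)[C@@H](O[Si](C)(C)C(C)(C)C)C/C=C(\C)C[C@@H](OC(=O)c3ccoc3)[C@@H]12 | intermediate
22 | (1R,3S,6S,7R,8R,10R)-1,10-epoxy-3-(tert-butyldimethylsilyloxy)-8-(furan-3-carbonyloxy)germacra-4Z,11(13)-dien-12,6-olide | C=C1C(=O)O[C@H]2/C=C(/C)[C@@H](O[Si](C)(C)C(C)(C)C)C[C@H]3O[C@]3(C)C[C@@H](OC(=O)c3ccoc3)[C@@H]12 | intermediate
23 | (1R,3S,6S,7R,8R,10R)-1,10-epoxy-8-(furan-3-carbonyloxy)-3-hydroxygermacra-4Z,11(13)-dien-12,6-olide (CNP0390850.1) | C=C1C(=O)O[C@H]2/C=C(/C)[C@@H](O)C[C@H]3O[C@]3(C)C[C@@H](OC(=O)c3ccoc3)[C@@H]12 | target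

Total step count: 16. Longest linear sequence: 14 steps (steps 1–7 and 10–16).

Steps most likely to fail

Step 14 (the step that goes beyond known chemistry). The ring closure may lose out to intermolecular coupling and oligomerisation, to addition of the C9 radical or of low-valent nickel to the α-methylene lactone, or to elimination or 1,2-shift of the β-acyloxy group. The fallback uses known chemistry, sets out from 19 and comes back at 21. Finkelstein exchange (NaI, acetone) gives iodide 20 as an isolated compound. Photoinduced radical borylation of 20 with bis(catecholato)diboron in DMA under blue light should give the catechol boronate F1, which is transesterified in the same flask with pinacol and Et3N to the pinacol boronate F2. Intramolecular alkyl Suzuki–Miyaura coupling of F2 with its own alkenyl iodide (Pd(dppf)Cl2, Ag2O, K2CO3, THF, 60 °C, high dilution) then closes the same C9–C10 bond by a two-electron transmetalation pathway and should deliver 21.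

Step 15. The peracid may attack the other exposed face of C1=C10 if the alternative ring conformer is populated (poor facial selectivity), or C4=C5 may be oxidised in competition. The fallback sets out from 21 and comes back at 22: reagent-controlled Shi epoxidation with the fructose-derived ketone (the enantiomer matched to the 1R,10R face), Oxone, K2CO3-buffered MeCN/dimethoxymethane/H2O, 0 °C, which replaces substrate control by catalyst control on the E-trisubstituted olefin; this fallback makes no new compound (F0).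

Step 10. Bond formation may occur on the other face of the allylindium (anti to the CH2 arm of the dioxolane instead of anti to the C8–O bond), which would give C6 and C7 in the wrong sense relative to C8. The fallback sets out from 9 and comes back at 19. It uses the enantiomeric building block, (R)-glyceraldehyde acetonide F3, which is taken through the same Baylis–Hillman reaction to adduct F4 and the same SN2′ bromination to bromide F5. Indium allylation of 9 with F5 then gives, through hydroxy ester F6, the cis-lactone F7 that already has the target configuration at C8. Acetonide cleavage gives diol F8 and primary tosylation gives tosylate F9. Acylation of F9 with furan-3-carbonyl chloride (pyridine, DMAP, CH2Cl2), with retention at C8 in place of the Mitsunobu inversion, gives 19.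

Further compounds

F1 | step 14 | (1R)-2-(1,3,2-benzodioxaborol-2-yl)-1-[(2S,3R)-2-[(1Z,3S,5E)-3-(tert-butyldimethylsilyloxy)-6-iodo-2-methylhepta-1,5-dien-1-yl]-4-methylidene-5-oxooxolan-3-yl]ethyl furan-3-carboxylate | C=C1C(=O)O[C@@H](/C=C(/C)[C@@H](O[Si](C)(C)C(C)(C)C)C/C=C(\C)I)[C@H]1[C@H](OC(=O)c2ccoc2)CB2Oc3ccccc3O2
F2 | step 14 | (1R)-1-[(2S,3R)-2-[(1Z,3S,5E)-3-(tert-butyldimethylsilyloxy)-6-iodo-2-methylhepta-1,5-dien-1-yl]-4-methylidene-5-oxooxolan-3-yl]-2-(4,4,5,5-tetramethyl-1,3,2-dioxaborolan-2-yl)ethyl furan-3-carboxylate | C=C1C(=O)O[C@@H](/C=C(/C)[C@@H](O[Si](C)(C)C(C)(C)C)C/C=C(\C)I)[C@H]1[C@H](OC(=O)c2ccoc2)CB2OC(C)(C)C(C)(C)O2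
F0 | step 15 | none | none
F3 | step 10 | (4R)-2,2-dimethyl-1,3-dioxolane-4-carbaldehyde ((R)-glyceraldehyde acetonide) | O=C[C@H]1COC(C)(C)O1
F4 | step 10 | methyl 2-{hydroxy[(4R)-2,2-dimethyl-1,3-dioxolan-4-yl]methyl}prop-2-enoate (both carbinol epimers) | C=C(C(=O)OC)C(O)[C@H]1COC(C)(C)O1
F5 | step 10 | methyl (2Z)-2-(bromomethyl)-3-[(4S)-2,2-dimethyl-1,3-dioxolan-4-yl]prop-2-enoate | COC(=O)/C(CBr)=C/[C@H]1COC(C)(C)O1
F6 | step 10 | methyl (3S,4S,5Z,7S,9E)-7-(tert-butyldimethylsilyloxy)-3-[(4S)-2,2-dimethyl-1,3-dioxolan-4-yl]-4-hydroxy-10-iodo-6-methyl-2-methylideneundeca-5,9-dienoate | C=C(C(=O)OC)[C@@H]([C@@H](O)/C=C(/C)[C@@H](O[Si](C)(C)C(C)(C)C)C/C=C(\C)I)[C@H]1COC(C)(C)O1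
F7 | step 10 | (4S,5S)-5-[(1Z,3S,5E)-3-(tert-butyldimethylsilyloxy)-6-iodo-2-methylhepta-1,5-dien-1-yl]-4-[(4S)-2,2-dimethyl-1,3-dioxolan-4-yl]-3-methylideneoxolan-2-one | C=C1C(=O)O[C@@H](/C=C(/C)[C@@H](O[Si](C)(C)C(C)(C)C)C/C=C(\C)I)[C@H]1[C@H]2COC(C)(C)O2
F8 | step 10 | (4R,5S)-5-[(1Z,3S,5E)-3-(tert-butyldimethylsilyloxy)-6-iodo-2-methylhepta-1,5-dien-1-yl]-4-[(1S)-1,2-dihydroxyethyl]-3-methylideneoxolan-2-one | C=C1C(=O)O[C@@H](/C=C(/C)[C@@H](O[Si](C)(C)C(C)(C)C)C/C=C(\C)I)[C@H]1[C@H](O)CO
F9 | step 10 | (2S)-2-[(2S,3R)-2-[(1Z,3S,5E)-3-(tert-butyldimethylsilyloxy)-6-iodo-2-methylhepta-1,5-dien-1-yl]-4-methylidene-5-oxooxolan-3-yl]-2-hydroxyethyl 4-methylbenzenesulfonate | C=C1C(=O)O[C@@H](/C=C(/C)[C@@H](O[Si](C)(C)C(C)(C)C)C/C=C(\C)I)[C@H]1[C@H](O)COS(=O)(=O)c2ccc(C)cc2
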